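**Retrosynthetic overview**
1. The ten-membered ring is closed last by ring-closing metathesis at C3=C4, between a C2 vinyl carbinol and a 2-substituted butadiene (C4, C5, C16).
2. The γ-lactone comes from a chelation-controlled propanoate aldol on a C8 ketone followed by lactonisation through O7; the C6 chloride comes from invertive chlorination of the allylic alcohol.
3. The fragments are joined at C8–C9 by adding a C9 alkyllithium (ring fragment) to a C8 Weinreb amide (tartrate fragment); the C9 oxygen is added by enolate hydroxylation.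
4. Ring fragment: a catalytic asymmetric Diels–Alder reaction builds the cyclohexenone (C1, C10); OsO4 on a 1,3-diene gives the cis C11/C12 diol.
5. Tartrate fragment: D-tartaric acid supplies C5–C8 (C6, C7). Ring order: cyclohexene (step 1), lactone (step 22), ten-membered ring (step 24).

Numbering used in names: locants C1–C20 are those of the target. C1 is the quaternary ring-fusion carbon (CH3 = C15), C2 (OAc), C3=C4 (Z), C5 (=C16H2), C6 (Cl), C7 (lactone O), C8 (OH), C9 (OAc), C10 (ring-fusion CH), C11 (OH, CH3 = C20), C12 (OAc), C13=C14, C17 (CH3 = C18), C19 (lactone C=O).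

Assumption: the sense of induction in step 2 is taken from the nearest known substrate classes; if it proves opposite, the mirror-image catalyst is used. In the other two reagent-controlled steps (1 and 20), the catalyst or reagent enantiomer is chosen to deliver the drawn configuration.

**Ring fragment (steps 1–9)**

Step 1
Reactants: 1 ethyl (E)-3-methyl-4-oxobut-2-enoate; 2 (E)-3-(tert-butyldimethylsilyloxy)-N,N-dimethylbuta-1,3-dien-1-amine (Rawal diene)
Product: 4 ethyl (1S,2S)-2-formyl-2-methyl-5-oxocyclohex-3-ene-1-carboxylate, via amino silyl enol ether cycloadduct 3 (not isolated)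
Conditions: trans-2,2-dimethyl-α,α,α′,α′-tetra(1-naphthyl)-1,3-dioxolane-4,5-dimethanol (20 mol %, the antipode that gives (1S,2S)-4), toluene, −78 → −40 °C; then HF (aq.), MeCN, 0 °C
Reagents that add atoms: none
Why: A hydrogen-bond-catalysed Diels–Alder reaction in which the nucleophilic CH2 terminus of the aminosiloxydiene bonds to the enal β-carbon (C10) while the chiral diol shields one face of the aldehyde-activated alkene, setting C1 and C10 with the trans relationship dictated by the E geometry of 1, after which acid unmasks the ketone and eliminates dimethylamine to give the C13=C14 enone.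

Step 2
Reactants: 4 ethyl (1S,2S)-2-formyl-2-methyl-5-oxocyclohex-3-ene-1-carboxylate
Product: 6 ethyl (1S,2S)-2-[(1R)-1-(tert-butyldimethylsilyloxy)prop-2-en-1-yl]-2-methyl-5-oxocyclohex-3-ene-1-carboxylate, via vinylzinc alkoxide 5 (not isolated)
Conditions: Zn(CH=CH2)2, (+)-3-exo-morpholinoisoborneol (10 mol %), toluene, 0 °C; then TBSOTf, 2,6-lutidine, CH2Cl2, −20 °C
Reagents that add atoms: divinylzinc, C=C[Zn]C=C; tert-butyldimethylsilyl triflate, CC(C)(C)[Si](C)(C)OS(=O)(=O)C(F)(F)F
Why: Amino-alcohol-catalysed vinylzinc addition to the non-enolisable neopentyl aldehyde (enone and ester are inert to organozincs) in which the ligand delivers vinyl to the Re face and sets C2 (R) under reagent control, the zinc alkoxide then being silylated in the same flask.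

Step 3
Reactants: 6 ethyl (1S,2S)-2-[(1R)-1-(tert-butyldimethylsilyloxy)prop-2-en-1-yl]-2-methyl-5-oxocyclohex-3-ene-1-carboxylate
Product: 8 ethyl 2-[(1R)-1-(tert-butyldimethylsilyloxy)prop-2-en-1-yl]-2,6-dimethyl-5-oxocyclohex-3-ene-1-carboxylate (C1 and C10 as in 6; both C11 epimers), via lithium dienolate 7 (not isolated)
Conditions: LiN(iPr)2, THF, −78 °C; MeI, −78 → −20 °C
Reagents that add atoms: iodomethane, CI
Why: Kinetic α′-deprotonation of the enone (no γ-hydrogen, and the ketone is far more acidic than the hindered ester) followed by enolate C-alkylation installs C20; the new C11 centre becomes sp2 in the next step, so its configuration does not matter.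

Step 4
Reactants: 8 C11-methylated enone
Product: 10 ethyl 2-[(1R)-1-(tert-butyldimethylsilyloxy)prop-2-en-1-yl]-2,6-dimethyl-5-(trifluoromethylsulfonyloxy)cyclohexa-3,5-diene-1-carboxylate (C1 and C10 as in 6), via potassium dienolate 9 (not isolated)
Conditions: KN(SiMe3)2, THF, −78 °C; PhNTf2, −78 → 0 °C
Reagents that add atoms: N-phenylbis(trifluoromethanesulfonimide), O=S(=O)(N(c1ccccc1)S(=O)(=O)C(F)(F)F)C(F)(F)F
Why: Enol triflate formation by O-sulfonylation of the only possible (cross-conjugated) dienolate gives the C11(CH3)=C12(OTf)–C13=C14 dienyl triflate without creating a stereocentre.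

Step 5
Reactants: 10 dienyl triflate
Product: 11 ethyl 2-[(1R)-1-(tert-butyldimethylsilyloxy)prop-2-en-1-yl]-2,6-dimethylcyclohexa-3,5-diene-1-carboxylate (C1 and C10 as in 6)
Conditions: Pd(OAc)2 (5 mol %), PPh3 (10 mol %), HCO2H, n-Bu3N, DMF, 60 °C
Reagents that add atoms: none
Why: Palladium-catalysed formate reduction of the vinyl triflate (oxidative addition, hydride transfer from formate, reductive elimination) leaves the C11=C12–C13=C14 diene and does not touch the ester, silyl ether or vinyl group.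

Step 6
Reactants: 11 diene ester
Product: 12 ethyl 2-[(1R)-1-(tert-butyldimethylsilyloxy)prop-2-en-1-yl]-5,6-dihydroxy-2,6-dimethylcyclohex-3-ene-1-carboxylate (cis-diol; C11 S; C12 R)
Conditions: OsO4 (5 mol %), N-methylmorpholine N-oxide (1.05 equiv), acetone/H2O, 0 °C
Reagents that add atoms: osmium tetroxide, O=[Os](=O)(=O)=O; N-methylmorpholine N-oxide, C[N+]1([O-])CCOCC1; water, O
Why: Upjohn syn-dihydroxylation takes the electron-rich trisubstituted C11=C12 bond of the diene (C13=C14 is flanked by quaternary C1 and the vinyl group is neopentylic and deactivated by its allylic silyloxy group) from the face anti to the allylic ester at C10, so both hydroxyls arrive cis to each other and trans to C9.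

Step 7
Reactants: 12 cis-diol ester
Product: 14 ethyl 5-(tert-butyldimethylsilyloxy)-2-[(1R)-1-(tert-butyldimethylsilyloxy)prop-2-en-1-yl]-2,6-dimethyl-6-(triethylsilyloxy)cyclohex-3-ene-1-carboxylate, via C12 mono-TBS ether 13 (not isolated)
Conditions: TBSOTf (1.05 equiv), 2,6-lutidine, CH2Cl2, −78 °C; then TESOTf (1.5 equiv), −78 → 0 °C
Reagents that add atoms: tert-butyldimethylsilyl triflate, CC(C)(C)[Si](C)(C)OS(=O)(=O)C(F)(F)F; triethylsilyl triflate, CC[Si](CC)(CC)OS(=O)(=O)C(F)(F)F
Why: Silyl ether protection in which the secondary allylic C12 hydroxyl reacts first with the bulky silyl triflate at −78 °C and the hindered tertiary C11 hydroxyl is then capped with the smaller, later acid-removable triethylsilyl group.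

Step 8
Reactants: 14 bis-silylated ester
Product: 15 primary alcohol [the ring of 14 with CO2Et replaced by CH2OH (C9)]
Conditions: i-Bu2AlH (2.5 equiv), CH2Cl2, −78 → 0 °C; Rochelle salt work-up
Reagents that add atoms: none
Why: Hydride reduction of the ester to the primary alcohol, with no stereocentre affected.

Step 9
Reactants: 15 primary alcohol
Product: 16 primary iodide [the ring of 14 with CO2Et replaced by CH2I (C9)]
Conditions: I2, PPh3, imidazole, toluene/MeCN, 0 °C → rt
Reagents that add atoms: iodine, II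
Why: Appel-type (Garegg–Samuelsson) iodination through an alkoxyphosphonium ion, with SN2 displacement at the primary carbon.

**Tartrate fragment (steps 10–18)**

Step 10
Reactants: 17 D-(−)-tartaric acid
Product: 18 dimethyl (2S,3S)-tartrate
Conditions: MeOH, H2SO4 (cat.), reflux
Reagents that add atoms: methanol, CO
Why: Fischer esterification, which leaves both carbinol centres (future C6 and C7) untouched.

Step 11
Reactants: 18 dimethyl (2S,3S)-tartrate
Product: 19 dimethyl (4S,5S)-2,2-dimethyl-1,3-dioxolane-4,5-dicarboxylate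
Conditions: Me2C(OMe)2, p-toluenesulfonic acid (cat.), cyclohexane, reflux
Reagents that add atoms: 2,2-dimethoxypropane, COC(C)(C)OC
Why: Acid-catalysed transketalisation locks the threo diol as the trans-dioxolane with retention at both centres.

Step 12
Reactants: 19 acetonide diester
Product: 20 (4S,5S)-5-(methoxycarbonyl)-2,2-dimethyl-1,3-dioxolane-4-carboxylic acid
Conditions: KOH (1.0 equiv), MeOH, 0 °C → rt; then aq. HCl to pH 3
Reagents that add atoms: potassium hydroxide, [K+].[OH-]
Why: Monosaponification of a C2-symmetric diester, whose two ester groups are homotopic and whose monocarboxylate resists a second hydrolysis.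

Step 13
Reactants: 20 mono-acid
Product: 21 methyl (4S,5R)-5-(hydroxymethyl)-2,2-dimethyl-1,3-dioxolane-4-carboxylate
Conditions: BH3·SMe2, THF, 0 °C → rt
Reagents that add atoms: none
Why: Chemoselective borane reduction of the carboxylic acid in the presence of the ester.

Step 14
Reactants: 21 hydroxy ester
Product: 22 methyl (4S,5S)-5-formyl-2,2-dimethyl-1,3-dioxolane-4-carboxylate
Conditions: PhI(OAc)2, TEMPO (2,2,6,6-tetramethylpiperidine-1-oxyl, 10 mol %), CH2Cl2, rt
Reagents that add atoms: none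
Why: Oxoammonium (TEMPO) oxidation of the primary alcohol to the aldehyde under non-epimerising conditions.

Step 15
Reactants: 22 aldehyde ester
Product: 23 methyl (4S,5R)-5-ethynyl-2,2-dimethyl-1,3-dioxolane-4-carboxylate
Conditions: dimethyl (1-diazo-2-oxopropyl)phosphonate, K2CO3, MeOH, 0 °C → rt
Reagents that add atoms: dimethyl (1-diazo-2-oxopropyl)phosphonate, COP(=O)(OC)C(=[N+]=[N-])C(C)=O
Why: Seyferth–Gilbert homologation in the Ohira–Bestmann variant gives the terminal alkyne (C5≡C4), and the trans-dioxolane is the thermodynamically preferred arrangement so the α-centre is not at risk.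

Step 16
Reactants: 23 alkyne ester
Product: 24 methyl (4S,5R)-5-(buta-1,3-dien-2-yl)-2,2-dimethyl-1,3-dioxolane-4-carboxylate
Conditions: ethylene (1 atm), second-generation Grubbs catalyst (H2IMes)(PCy3)Cl2Ru=CHPh (5 mol %), CH2Cl2, rt
Reagents that add atoms: ethylene, C=C
Why: Enyne cross-metathesis with ethylene converts the terminal alkyne into the 2-substituted buta-1,3-diene that carries C16 and the alkylidene needed at C4.

Step 17
Reactants: 24 diene ester
Product: 25 (4S,5R)-5-(buta-1,3-dien-2-yl)-2,2-dimethyl-1,3-dioxolane-4-carboxylic acid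
Conditions: LiOH, THF/H2O, 0 °C; then aq. HCl to pH 3 at 0 °C
Reagents that add atoms: lithium hydroxide, [Li+].[OH-]
Why: Ester saponification under cold conditions that do not epimerise the α-alkoxy centre.

Step 18
Reactants: 25 diene acid
Product: 27 (4S,5R)-5-(buta-1,3-dien-2-yl)-N-methoxy-N,2,2-trimethyl-1,3-dioxolane-4-carboxamide, via acyl imidazole 26 (not isolated)
Conditions: 1,1′-carbonyldiimidazole, CH2Cl2, rt; then MeNH(OMe)·HCl, rt
Reagents that add atoms: N,O-dimethylhydroxylamine hydrochloride, CNOC.Cl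
Why: Weinreb amide formation by acyl imidazole activation and aminolysis.

**Fragment union and completion (steps 19–26)**

Step 19
Reactants: 16 primary iodide; 27 Weinreb amide
Product: 29 ketone 1-[(4S,5R)-5-(buta-1,3-dien-2-yl)-2,2-dimethyl-1,3-dioxolan-4-yl]-2-(ring of 16)ethan-1-one (C9H2–C8=O), via primary alkyllithium 28 (not isolated)
Conditions: 16, t-BuLi (2.1 equiv), Et2O/pentane, −78 °C; then 27, −78 °C; aq. NH4Cl
Reagents that add atoms: none
Why: Iodine–lithium exchange gives a primary alkyllithium (kept at −78 °C in a non-polar medium to suppress 5-exo carbolithiation and retro-Brook silyl shift) whose addition to the Weinreb amide stops at the chelated tetrahedral adduct and releases the ketone on work-up (Weinreb ketone synthesis), forming the C8–C9 bond.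

Step 20
Reactants: 29 ketone
Product: 32 (9R)-9-(tert-butyldimethylsilyloxy) ketone, via potassium enolate 30 (not isolated), via potassium alkoxide 31 (not isolated)
Conditions: KN(SiMe3)2 (1.1 equiv), THF, −78 °C; the (camphorsulfonyl)oxaziridine antipode that gives the (9R) product, −78 °C; then TBSOTf, −78 → −40 °C
Reagents that add atoms: (camphorsulfonyl)oxaziridine, CC1(C)C2CCC13CS(=O)(=O)N4OC34C2; tert-butyldimethylsilyl triflate, CC(C)(C)[Si](C)(C)OS(=O)(=O)C(F)(F)F
Why: Kinetic enolisation towards the C9 methylene (away from the dioxolane carbon) gives the Z-enolate, which undergoes Davis oxaziridine hydroxylation under reagent control to set C9 (R), and the resulting alkoxide is silylated in the same flask.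

Step 21
Reactants: 32 (9R)-silyloxy ketone; 33 methyl propanoate
Product: 35 β-hydroxy ester [C8(OH)–C17H(CH3)–CO2CH3; C8 as in the target; both C17 epimers], via lithium ester enolate 34 (not isolated)
Conditions: 33, LiN(iPr)2, THF, −78 °C; then 32 premixed with anhydrous CeCl3, THF, −78 °C; aq. NH4Cl
Reagents that add atoms: none
Why: Aldol addition of the ester enolate to the ketone under Cram chelation control, in which the metal bridges the ketone oxygen and the dioxolane oxygen at C7 so that the nucleophile enters anti to the C6 substituent and sets C8 with the target configuration, while C17 forms as a mixture that converges in step 22.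

Step 22
Reactants: 35 β-hydroxy ester
Product: 37 γ-lactone allylic alcohol [lactone O7–C19; free OH at C6 (R), C8 and C11; 17R], via tetraol methyl ester 36 (not isolated)
Conditions: CeCl3·7H2O, oxalic acid, MeCN, rt; then DBU (1,8-diazabicyclo[5.4.0]undec-7-ene), toluene, 60 °C
Reagents that add atoms: none
Why: Mild acid hydrolysis removes the acetonide and the tertiary triethylsilyl ether but spares the secondary TBS ethers, the C7 hydroxyl then closes the five-membered lactone (lactonisation by 5-exo-trig acyl transfer, favoured over the six-membered ring through O6), and DBU equilibrates C17 to the more stable epimer with its methyl trans to the bulky C9 substituent (17R).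

Step 23
Reactants: 37 lactone allylic alcohol
Product: 38 (6S)-allylic chloride triene
Conditions: Cl3CC(O)CCl3, PPh3, CH2Cl2, −20 → 0 °C
Reagents that add atoms: hexachloroacetone, ClC(Cl)(Cl)C(=O)C(Cl)(Cl)Cl
Why: Magid chlorination, in which the alkoxyphosphonium chloride ion pair collapses by SN2 at the secondary allylic carbon with inversion and without allylic transposition to set C6 (S), the tertiary hydroxyls being unreactive at this temperature.

Step 24
Reactants: 38 allylic chloride triene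
Product: 39 ten-membered (3Z)-diene macrocycle as its 2,9,12-tris(tert-butyldimethylsilyl) ether
Conditions: second-generation Grubbs catalyst (H2IMes)(PCy3)Cl2Ru=CHPh (15 mol %, in portions), toluene (1 mM), 80 °C, argon sparge
Reagents that add atoms: none
Why: Ring-closing metathesis in which ruthenium loads on the unhindered monosubstituted terminus of the butadiene (C4) and closes onto the C2 vinyl group with loss of ethylene, the trans-fused cyclohexene and the lactone pre-organising the chain and the ten-membered ring accommodating only the Z alkene.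

Step 25
Reactants: 39 macrocyclic tris-silyl ether
Product: 40 macrocyclic pentaol (free OH at C2, C8, C9, C11, C12)
Conditions: HF·pyridine, pyridine, THF, 0 °C → rt
Reagents that add atoms: none
Why: Fluoride-mediated silyl ether cleavage under buffered conditions that the allylic chloride, diene and lactone tolerate.

Step 26
Reactants: 40 macrocyclic pentaol
Product: 41 CNP0285654.4 (target)
Conditions: Ac2O, pyridine, 4-(dimethylamino)pyridine (cat.), CH2Cl2, 0 °C → rt
Reagents that add atoms: acetic anhydride, CC(=O)OC(C)=O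
Why: Nucleophile-catalysed acetylation of the three secondary hydroxyls (C2, C9, C12), which leaves the tertiary hydroxyls at C8 and C11 free.

**Compound list**

1 | ethyl (E)-3-methyl-4-oxobut-2-enoate | CCOC(=O)/C=C(\C)C=O | starting material
2 | (E)-3-(tert-butyldimethylsilyloxy)-N,N-dimethylbuta-1,3-dien-1-amine (Rawal diene) | C=C(O[Si](C)(C)C(C)(C)C)/C=C/N(C)C | starting material
3 | cycloadduct, ethyl 5-(tert-butyldimethylsilyloxy)-3-(dimethylamino)-2-formyl-2-methylcyclohex-4-ene-1-carboxylate (C1, C10 as in 4; amine carbon as epimers) | O=C[C@@]1(C)C(N(C)C)C=C(O[Si](C)(C)C(C)(C)C)C[C@@H]1C(=O)OCC | intermediate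
4 | ethyl (1S,2S)-2-formyl-2-methyl-5-oxocyclohex-3-ene-1-carboxylate (CHO and CO2Et trans) | O=C[C@@]1(C)C=CC(=O)C[C@@H]1C(=O)OCC | intermediate
5 | vinylzinc alkoxide of the (2R)-vinyl carbinol derived from 4 | C=C[C@@H](O[Zn]C=C)[C@@]1(C)C=CC(=O)C[C@@H]1C(=O)OCC | intermediate
6 | ethyl (1S,2S)-2-[(1R)-1-(tert-butyldimethylsilyloxy)prop-2-en-1-yl]-2-methyl-5-oxocyclohex-3-ene-1-carboxylate | C=C[C@@H](O[Si](C)(C)C(C)(C)C)[C@@]1(C)C=CC(=O)C[C@@H]1C(=O)OCC | intermediate
7 | lithium cross-conjugated dienolate of 6 (C11=C12–OLi) | C=C[C@@H](O[Si](C)(C)C(C)(C)C)[C@@]1(C)C=CC(O[Li])=C[C@@H]1C(=O)OCC | intermediate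
8 | ethyl 2-[(1R)-1-(tert-butyldimethylsilyloxy)prop-2-en-1-yl]-2,6-dimethyl-5-oxocyclohex-3-ene-1-carboxylate (C1, C10 as in 6; C11 epimers) | C=C[C@@H](O[Si](C)(C)C(C)(C)C)[C@@]1(C)C=CC(=O)C(C)[C@@H]1C(=O)OCC | intermediate
9 | potassium dienolate of 8 | C=C[C@@H](O[Si](C)(C)C(C)(C)C)[C@@]1(C)C=CC(O[K])=C(C)[C@@H]1C(=O)OCC | intermediate
10 | dienyl triflate, ethyl 2-[(1R)-1-(tert-butyldimethylsilyloxy)prop-2-en-1-yl]-2,6-dimethyl-5-(trifluoromethylsulfonyloxy)cyclohexa-3,5-diene-1-carboxylate | C=C[C@@H](O[Si](C)(C)C(C)(C)C)[C@@]1(C)C=CC(OS(=O)(=O)C(F)(F)F)=C(C)[C@@H]1C(=O)OCC | intermediate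
11 | diene ester, ethyl 2-[(1R)-1-(tert-butyldimethylsilyloxy)prop-2-en-1-yl]-2,6-dimethylcyclohexa-3,5-diene-1-carboxylate | C=C[C@@H](O[Si](C)(C)C(C)(C)C)[C@@]1(C)C=CC=C(C)[C@@H]1C(=O)OCC | intermediate
12 | cis-diol ester (C11 S, C12 R; both OH trans to the ester) | C=C[C@@H](O[Si](C)(C)C(C)(C)C)[C@@]1(C)C=C[C@@H](O)[C@@](C)(O)[C@@H]1C(=O)OCC | intermediate
13 | C12 mono-TBS ether of 12 (C11 OH free) | C=C[C@@H](O[Si](C)(C)C(C)(C)C)[C@@]1(C)C=C[C@@H](O[Si](C)(C)C(C)(C)C)[C@@](C)(O)[C@@H]1C(=O)OCC | intermediate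
14 | ester with C2-OTBS, C12-OTBS, C11-OTES | C=C[C@@H](O[Si](C)(C)C(C)(C)C)[C@@]1(C)C=C[C@@H](O[Si](C)(C)C(C)(C)C)[C@@](C)(O[Si](CC)(CC)CC)[C@@H]1C(=O)OCC | intermediate
15 | primary alcohol (C9H2OH) from 14 | C=C[C@@H](O[Si](C)(C)C(C)(C)C)[C@@]1(C)C=C[C@@H](O[Si](C)(C)C(C)(C)C)[C@@](C)(O[Si](CC)(CC)CC)[C@@H]1CO | intermediate
16 | primary iodide (C9H2I), ring fragment | C=C[C@@H](O[Si](C)(C)C(C)(C)C)[C@@]1(C)C=C[C@@H](O[Si](C)(C)C(C)(C)C)[C@@](C)(O[Si](CC)(CC)CC)[C@@H]1CI | intermediate
17 | D-(−)-tartaric acid, (2S,3S) | O=C(O)[C@@H](O)[C@H](O)C(=O)O | starting material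
18 | dimethyl (2S,3S)-tartrate | COC(=O)[C@@H](O)[C@H](O)C(=O)OC | intermediate
19 | dimethyl (4S,5S)-2,2-dimethyl-1,3-dioxolane-4,5-dicarboxylate | COC(=O)[C@H]1OC(C)(C)O[C@@H]1C(=O)OC | intermediate
20 | (4S,5S)-5-(methoxycarbonyl)-2,2-dimethyl-1,3-dioxolane-4-carboxylic acid | COC(=O)[C@H]1OC(C)(C)O[C@@H]1C(=O)O | intermediate
21 | methyl (4S,5R)-5-(hydroxymethyl)-2,2-dimethyl-1,3-dioxolane-4-carboxylate | COC(=O)[C@H]1OC(C)(C)O[C@@H]1CO | intermediate
22 | methyl (4S,5S)-5-formyl-2,2-dimethyl-1,3-dioxolane-4-carboxylate | COC(=O)[C@H]1OC(C)(C)O[C@@H]1C=O | intermediate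
23 | methyl (4S,5R)-5-ethynyl-2,2-dimethyl-1,3-dioxolane-4-carboxylate | COC(=O)[C@H]1OC(C)(C)O[C@@H]1C#C | intermediate
24 | methyl (4S,5R)-5-(buta-1,3-dien-2-yl)-2,2-dimethyl-1,3-dioxolane-4-carboxylate | COC(=O)[C@H]1OC(C)(C)O[C@@H]1C(=C)C=C | intermediate
25 | (4S,5R)-5-(buta-1,3-dien-2-yl)-2,2-dimethyl-1,3-dioxolane-4-carboxylic acid | OC(=O)[C@H]1OC(C)(C)O[C@@H]1C(=C)C=C | intermediate
26 | acyl imidazole of 25 | O=C(n1ccnc1)[C@H]2OC(C)(C)O[C@@H]2C(=C)C=C | intermediate
27 | (4S,5R)-5-(buta-1,3-dien-2-yl)-N-methoxy-N,2,2-trimethyl-1,3-dioxolane-4-carboxamide (Weinreb amide) | CON(C)C(=O)[C@H]1OC(C)(C)O[C@@H]1C(=C)C=C | intermediate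
28 | primary alkyllithium from 16 (C9H2Li) | C=C[C@@H](O[Si](C)(C)C(C)(C)C)[C@@]1(C)C=C[C@@H](O[Si](C)(C)C(C)(C)C)[C@@](C)(O[Si](CC)(CC)CC)[C@@H]1C[Li] | intermediate
29 | coupled ketone (C9H2–C8(=O)–C7 dioxolane, diene at C5) | C=C[C@@H](O[Si](C)(C)C(C)(C)C)[C@@]1(C)C=C[C@@H](O[Si](C)(C)C(C)(C)C)[C@@](C)(O[Si](CC)(CC)CC)[C@@H]1CC(=O)[C@H]2OC(C)(C)O[C@@H]2C(=C)C=C | intermediate
30 | (Z)-potassium enolate of 29 (C9=C8–OK) | C=C[C@@H](O[Si](C)(C)C(C)(C)C)[C@@]1(C)C=C[C@@H](O[Si](C)(C)C(C)(C)C)[C@@](C)(O[Si](CC)(CC)CC)[C@@H]1/C=C(\O[K])[C@H]2OC(C)(C)O[C@@H]2C(=C)C=C | intermediate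
31 | potassium alkoxide of the (9R)-α-hydroxy ketone | C=C[C@@H](O[Si](C)(C)C(C)(C)C)[C@@]1(C)C=C[C@@H](O[Si](C)(C)C(C)(C)C)[C@@](C)(O[Si](CC)(CC)CC)[C@@H]1[C@@H](O[K])C(=O)[C@H]2OC(C)(C)O[C@@H]2C(=C)C=C | intermediate
32 | (9R)-9-(tert-butyldimethylsilyloxy) C8 ketone | C=C[C@@H](O[Si](C)(C)C(C)(C)C)[C@@]1(C)C=C[C@@H](O[Si](C)(C)C(C)(C)C)[C@@](C)(O[Si](CC)(CC)CC)[C@@H]1[C@@H](O[Si](C)(C)C(C)(C)C)C(=O)[C@H]2OC(C)(C)O[C@@H]2C(=C)C=C | intermediate
33 | methyl propanoate | CCC(=O)OC | starting material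
34 | lithium enolate of methyl propanoate | CC=C(OC)O[Li] | intermediate
35 | aldol adduct, tertiary C8 alcohol with CH(CH3)CO2CH3 at C8 (C8 as in target; C17 epimers) | C=C[C@@H](O[Si](C)(C)C(C)(C)C)[C@@]1(C)C=C[C@@H](O[Si](C)(C)C(C)(C)C)[C@@](C)(O[Si](CC)(CC)CC)[C@@H]1[C@@H](O[Si](C)(C)C(C)(C)C)[C@](O)(C(C)C(=O)OC)[C@H]2OC(C)(C)O[C@@H]2C(=C)C=C | intermediate
36 | tetraol methyl ester (OH at C6, C7, C8, C11; C17 epimers) | C=C[C@@H](O[Si](C)(C)C(C)(C)C)[C@@]1(C)C=C[C@@H](O[Si](C)(C)C(C)(C)C)[C@@](C)(O)[C@@H]1[C@@H](O[Si](C)(C)C(C)(C)C)[C@](O)(C(C)C(=O)OC)[C@@H](O)[C@H](O)C(=C)C=C | intermediate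
37 | γ-lactone allylic alcohol (6R-OH, 17R; OH at C8, C11; TBS at O2, O9, O12) | C=C[C@@H](O[Si](C)(C)C(C)(C)C)[C@@]1(C)C=C[C@@H](O[Si](C)(C)C(C)(C)C)[C@@](C)(O)[C@@H]1[C@@H](O[Si](C)(C)C(C)(C)C)[C@]2(O)[C@@H](C)C(=O)O[C@H]2[C@H](O)C(=C)C=C | intermediate
38 | (6S)-allylic chloride triene | C=C[C@@H](O[Si](C)(C)C(C)(C)C)[C@@]1(C)C=C[C@@H](O[Si](C)(C)C(C)(C)C)[C@@](C)(O)[C@@H]1[C@@H](O[Si](C)(C)C(C)(C)C)[C@]2(O)[C@@H](C)C(=O)O[C@H]2[C@@H](Cl)C(=C)C=C | intermediate
39 | ten-membered (3Z) macrocycle, 2,9,12-tris-TBS ether | C=C1/C=C\[C@@H](O[Si](C)(C)C(C)(C)C)[C@@]2(C)C=C[C@@H](O[Si](C)(C)C(C)(C)C)[C@@](C)(O)[C@@H]2[C@@H](O[Si](C)(C)C(C)(C)C)[C@]2(O)[C@@H](C)C(=O)O[C@H]2[C@H]1Cl | intermediate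
40 | macrocyclic pentaol (OH at C2, C8, C9, C11, C12) | C=C1/C=C\[C@@H](O)[C@@]2(C)C=C[C@@H](O)[C@@](C)(O)[C@@H]2[C@@H](O)[C@]2(O)[C@@H](C)C(=O)O[C@H]2[C@H]1Cl | intermediate
41 | CNP0285654.4, (1S,2R,3Z,6S,7R,8R,9R,10S,11S,12R,17R)-2,9,12-triacetoxy-6-chloro-8,11-dihydroxy-briara-3,5(16),13-triene 19,7-lactone | C=C1/C=C\[C@@H](OC(C)=O)[C@@]2(C)C=C[C@@H](OC(C)=O)[C@@](C)(O)[C@@H]2[C@@H](OC(C)=O)[C@]2(O)[C@@H](C)C(=O)O[C@H]2[C@H]1Cl | target

**Totals and risks**

Total step count: 26. Longest linear sequence: 17 steps (steps 1–9 then 19–26; the tartaric acid branch, steps 10–18 then 19–26, is equally long).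

Three steps most likely to fail:

Step 20 (C9 hydroxylation; regiochemistry of enolisation and the C9 configuration may be poor). The fallback sets out from ketone 29. Soft enolisation (TBSOTf, Et3N, CH2Cl2, −78 °C) gives the (Z)-silyl enol ether F1. Shi asymmetric epoxidation of F1 follows, using the fructose-derived Shi ketone (1,2:4,5-di-O-isopropylidene-β-D-erythro-2,3-hexodiulo-2,6-pyranose) of the enantiomeric series that gives 9R, with Oxone (2KHSO5·KHSO4·K2SO4) and K2CO3 buffer in MeCN/dimethoxymethane/H2O at 0 °C. This oxidises only the electron-rich enol ether, and the silyloxy epoxide opens in the flask to the (9R)-α-hydroxy ketone F2. Silylation of F2 (TBSOTf, 2,6-lutidine, CH2Cl2, −78 °C) returns to the route at 32.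

Step 21 (addition to the doubly α-branched ketone may be slow or poorly face-selective). The fallback sets out from 32. The smaller lithium enolate of methyl acetate (LiN(iPr)2, THF, −78 °C, CeCl3) adds under the same chelation control to give the β-hydroxy acetate F3. Fráter–Seebach methylation of the dianion of F3 (LiN(iPr)2 2.2 equiv, then MeI, THF, −78 → −20 °C) installs C18 and returns to the route at 35, whose C17 epimers converge in step 22 as before.

Step 24 (ring-closing metathesis may stall or oligomerise). The fallback sets out from lactone allylic alcohol 37. Ring closure is run on the free allylic alcohol, a substrate with a different conformational bias and a hydroxyl next to the diene that assists catalyst loading (same ruthenium catalyst, toluene, 1 mM, 80 °C). This gives the macrocyclic allylic alcohol F4. Magid chlorination of F4 (hexachloroacetone, PPh3, CH2Cl2, −20 °C) then installs the C6 chloride with inversion and returns to the route at 39.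

**Further compounds**

F1 | step 20 | (Z)-tert-butyldimethylsilyl enol ether of ketone 29 (C9=C8–OTBS) | C=C[C@@H](O[Si](C)(C)C(C)(C)C)[C@@]1(C)C=C[C@@H](O[Si](C)(C)C(C)(C)C)[C@@](C)(O[Si](CC)(CC)CC)[C@@H]1/C=C(\O[Si](C)(C)C(C)(C)C)[C@H]2OC(C)(C)O[C@@H]2C(=C)C=C
F2 | step 20 | (9R)-α-hydroxy ketone (free C9 OH) | C=C[C@@H](O[Si](C)(C)C(C)(C)C)[C@@]1(C)C=C[C@@H](O[Si](C)(C)C(C)(C)C)[C@@](C)(O[Si](CC)(CC)CC)[C@@H]1[C@@H](O)C(=O)[C@H]2OC(C)(C)O[C@@H]2C(=C)C=C
F3 | step 21 | β-hydroxy acetate, tertiary C8 alcohol with CH2CO2CH3 at C8 | C=C[C@@H](O[Si](C)(C)C(C)(C)C)[C@@]1(C)C=C[C@@H](O[Si](C)(C)C(C)(C)C)[C@@](C)(O[Si](CC)(CC)CC)[C@@H]1[C@@H](O[Si](C)(C)C(C)(C)C)[C@](O)(CC(=O)OC)[C@H]2OC(C)(C)O[C@@H]2C(=C)C=C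
F4 | step 24 | ten-membered (3Z) macrocyclic allylic alcohol (6R-OH), 2,9,12-tris-TBS ether | C=C1/C=C\[C@@H](O[Si](C)(C)C(C)(C)C)[C@@]2(C)C=C[C@@H](O[Si](C)(C)C(C)(C)C)[C@@](C)(O)[C@@H]2[C@@H](O[Si](C)(C)C(C)(C)C)[C@]2(O)[C@@H](C)C(=O)O[C@H]2[C@@H]1O
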